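**Retrosynthetic overview**
- Target ⇒ ring C closed last, by loss of two MeOH from a 2-hydroxyaryl β-keto dimethyl acetal.
- β-Keto acetal ⇒ biomimetic oxidative 1,2-aryl shift of a 2'-hydroxychalcone (Tl(III)); the C3–aryl bond is made by migration, not by 3-halochromone cross-coupling or a deoxybenzoin.
- Chalcone ⇒ Claisen–Schmidt condensation of paeonol with 5-methoxy-2,2-dimethyl-2H-chromene-6-carbaldehyde.
- Aldehyde ⇒ O-methylation of the product of chelation-controlled chromenylation (aldol / oxa-6π) of 2,4-dihydroxybenzaldehyde with prenal.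
- Ring order: both benzene rings are bought; the dimethylpyran ring is formed first (step 1); the γ-pyranone ring C is formed last (step 5).

Assumption: the target has no stereocentre and no stereogenic acyclic double bond, so "single enantiomer" reduces to the achiral compound itself; transient stereocentres are racemic and are erased.

**Step 1**
Reactants: 1 2,4-dihydroxybenzaldehyde; 2 3-methylbut-2-enal (prenal)
Product: 4 5-hydroxy-2,2-dimethyl-2H-chromene-6-carbaldehyde, via ortho-quinone methide 3 (not isolated)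
Conditions: 2 (2 equiv), pyridine, 140 °C (sealed tube), 16 h
Reagents that add atoms: none
Why: The 2-OH is locked in a hydrogen bond to the formyl group, so Knoevenagel-type aldol condensation occurs at C3 through the 4-OH enol unit to give quinone methide 3, which closes by oxa-6π-electrocyclisation to the angular chromene (no stereocentre formed).

**Step 2**
Reactants: 4 5-hydroxy-2,2-dimethyl-2H-chromene-6-carbaldehyde
Product: 5 5-methoxy-2,2-dimethyl-2H-chromene-6-carbaldehyde
Conditions: MeI (3 equiv), K2CO3 (2 equiv), DMF, 40 °C, 12 h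
Reagents that add atoms: iodomethane, CI
Why: Williamson O-methylation (SN2) of the phenoxide, which K2CO3 in DMF frees from its hydrogen bond, while the aldehyde and the chromene olefin are inert.

**Step 3**
Reactants: 5 5-methoxy-2,2-dimethyl-2H-chromene-6-carbaldehyde; 6 1-(2-hydroxy-4-methoxyphenyl)ethan-1-one (paeonol)
Product: 8 (E)-1-(2-hydroxy-4-methoxyphenyl)-3-(5-methoxy-2,2-dimethyl-2H-chromen-6-yl)prop-2-en-1-one, via aldol adduct 7 (not isolated)
Conditions: KOH (50% aq.), EtOH, rt, 48 h
Reagents that add atoms: none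
Why: Claisen–Schmidt condensation, in which the acetophenone enolate adds to the non-enolisable aldehyde and aldol 7 loses water by E1cB to the thermodynamically favoured E-enone (this geometry is consumed in step 4).

**Step 4**
Reactants: 8 (E)-1-(2-hydroxy-4-methoxyphenyl)-3-(5-methoxy-2,2-dimethyl-2H-chromen-6-yl)prop-2-en-1-one
Product: 9 1-(2-hydroxy-4-methoxyphenyl)-3,3-dimethoxy-2-(5-methoxy-2,2-dimethyl-2H-chromen-6-yl)propan-1-one (racemic)
Conditions: Tl(NO3)3·3H2O (1.05 equiv), MeOH–HC(OMe)3 (1:1), −10 → 0 °C, 30 min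
Reagents that add atoms: methanol, CO (two equivalents are incorporated)
Why: Tl(III)-mediated oxidative 1,2-aryl migration (biomimetic chalcone-to-isoflavonoid rearrangement), in which oxythallation of the enone C=C places MeOH on the benzylic carbon, the ortho,para-dioxygenated aryl ring shifts to the α-carbon as Tl(I) leaves, and the resulting oxocarbenium ion is trapped by MeOH as the dimethyl acetal; the new stereocentre is racemic and is destroyed in step 5.

**Step 5**
Reactants: 9 1-(2-hydroxy-4-methoxyphenyl)-3,3-dimethoxy-2-(5-methoxy-2,2-dimethyl-2H-chromen-6-yl)propan-1-one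
Product: 11 7-methoxy-3-(5-methoxy-2,2-dimethyl-2H-chromen-6-yl)-4H-chromen-4-one (target), via 2-methoxyisoflavanone 10 (not isolated)
Conditions: p-TsOH·H2O (10 mol%), toluene, 70 °C, 2 h
Reagents that add atoms: none
Why: Acid-catalysed transacetalisation–elimination, in which the acetal ionises to an oxocarbenium ion, the 2-OH closes ring C to the cyclic acetal 10, and loss of the second methanol gives the conjugated γ-pyranone and removes the transient stereocentres.

**Compound list**
1 | 2,4-dihydroxybenzaldehyde | O=Cc1ccc(O)cc1O | starting material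
2 | 3-methylbut-2-enal (prenal) | CC(C)=CC=O | starting material
3 | 2-hydroxy-3-(3-methylbut-2-en-1-ylidene)-4-oxocyclohexa-1,5-diene-1-carbaldehyde (ortho-quinone methide, exocyclic C=C geometry undefined) | O=CC1=C(O)C(=CC=C(C)C)C(=O)C=C1 | intermediate
4 | 5-hydroxy-2,2-dimethyl-2H-chromene-6-carbaldehyde | CC1(C)C=Cc2c(O1)ccc(C=O)c2O | intermediate
5 | 5-methoxy-2,2-dimethyl-2H-chromene-6-carbaldehyde | COc1c(C=O)ccc2OC(C)(C)C=Cc12 | intermediate
6 | 1-(2-hydroxy-4-methoxyphenyl)ethan-1-one (paeonol) | CC(=O)c1ccc(OC)cc1O | starting material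
7 | 3-hydroxy-1-(2-hydroxy-4-methoxyphenyl)-3-(5-methoxy-2,2-dimethyl-2H-chromen-6-yl)propan-1-one (racemic aldol adduct) | COc1ccc(C(=O)CC(O)c2ccc3OC(C)(C)C=Cc3c2OC)c(O)c1 | intermediate
8 | (E)-1-(2-hydroxy-4-methoxyphenyl)-3-(5-methoxy-2,2-dimethyl-2H-chromen-6-yl)prop-2-en-1-one | COc1ccc(C(=O)/C=C/c2ccc3OC(C)(C)C=Cc3c2OC)c(O)c1 | intermediate
9 | 1-(2-hydroxy-4-methoxyphenyl)-3,3-dimethoxy-2-(5-methoxy-2,2-dimethyl-2H-chromen-6-yl)propan-1-one (racemic) | COc1ccc(C(=O)C(C(OC)OC)c2ccc3OC(C)(C)C=Cc3c2OC)c(O)c1 | intermediate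
10 | 2,7-dimethoxy-3-(5-methoxy-2,2-dimethyl-2H-chromen-6-yl)chroman-4-one (racemic, cis/trans mixture) | COC1Oc2cc(OC)ccc2C(=O)C1c1ccc2OC(C)(C)C=Cc2c1OC | intermediate
11 | 7-methoxy-3-(5-methoxy-2,2-dimethyl-2H-chromen-6-yl)-4H-chromen-4-one | COc1ccc2c(=O)c(-c3ccc4c(c3OC)C=CC(C)(C)O4)coc2c1 | target

**Totals**
Total step count: 5. Longest linear sequence: 5 steps (1 → 4 → 5 → 8 → 9 → 11); paeonol 6 enters as bought at step 3.

**Three steps most likely to fail**

Step 4 (highest risk). Tl(III) is an alkene-philic oxidant, and the electron-rich chromene C3=C4 bond sits on the same donor-rich ring that activates the enone. Selectivity relies on the gem-dimethyl group shielding the chromene olefin, on one equivalent of oxidant and on low temperature. Competing oxythallation of the chromene would cost the route here.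

The fallback sets out from 8 and comes back at 11, and replaces the electrophilic oxidant by a redox-neutral 1,2-shift. The 2'-OH of 8 is capped with MOMCl (NaH, DMF, 0 °C), because a free 2'-hydroxychalcone would undergo Algar–Flynn–Oyamada cyclisation in the next operation. This gives the MOM ether (E)-1-[4-methoxy-2-(methoxymethoxy)phenyl]-3-(5-methoxy-2,2-dimethyl-2H-chromen-6-yl)prop-2-en-1-one F1. Weitz–Scheffer epoxidation (30% H2O2, NaOH, MeOH–THF, 0 °C) is a nucleophilic oxidation that does not touch the electron-rich chromene olefin. It gives the racemic trans-epoxy ketone [4-methoxy-2-(methoxymethoxy)phenyl][(2S*,3R*)-3-(5-methoxy-2,2-dimethyl-2H-chromen-6-yl)oxiran-2-yl]methanone F2. BF3·OEt2 (CH2Cl2, −40 → 0 °C) opens the epoxide at the donor-stabilised benzylic carbon and the aroyl group migrates (House–Meinwald rearrangement). This gives the α-formyl deoxybenzoin 3-[4-methoxy-2-(methoxymethoxy)phenyl]-2-(5-methoxy-2,2-dimethyl-2H-chromen-6-yl)-3-oxopropanal F3. Catalytic HCl in MeOH at rt removes the MOM group, and the freed phenol closes onto the formyl group to the hemiacetal 2-hydroxy-7-methoxy-3-(5-methoxy-2,2-dimethyl-2H-chromen-6-yl)chroman-4-one F4. Dehydration of the hemiacetal gives 11.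

Step 5. After the aryl shift the chromene ring is no longer attached to an acceptor, so it is an electron-rich 2,2-dimethylchromene. Brønsted acid can protonate C3 and lead to dimerisation or solvent addition before the acetal has cyclised.

The fallback sets out from 9 and comes back at 11, and moves the ring closure to an anionic manifold with no proton source. Treatment of 9 with KOt-Bu (2.2 equiv, THF, 0 °C → rt) causes E1cB loss of methoxide from the enolate. This gives the β-methoxy enone 1-(2-hydroxy-4-methoxyphenyl)-3-methoxy-2-(5-methoxy-2,2-dimethyl-2H-chromen-6-yl)prop-2-en-1-one F5 (E/Z mixture, present as its phenoxide). Its phenoxide closes by intramolecular oxa-Michael addition to the enolate of 10, which expels the second methoxide to give 11.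

Step 1. The one-pot chromenylation can give moderate yields, through prenal self-condensation or some linear 7-hydroxy isomer.

The fallback sets out from 1 and comes back at 4 through the same quinone methide 3. It replaces the C-aldol by an O-alkylation and sigmatropic cascade. The non-chelated 4-OH of 1 is alkylated selectively with 3-chloro-3-methylbut-1-yne (K2CO3, KI, CuI cat., acetone, 60 °C) to give the aryl propargyl ether 2-hydroxy-4-[(2-methylbut-3-yn-2-yl)oxy]benzaldehyde F6. Heating (N,N-diethylaniline, 190 °C) brings about the aromatic propargyl Claisen rearrangement to C3, giving the allenyl phenol 2,4-dihydroxy-3-(3-methylbuta-1,2-dien-1-yl)benzaldehyde F7. A 1,5-H shift then leads to 3, and oxa-6π-electrocyclisation gives 4.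

**Further compounds**
F1 | step 4 | (E)-1-[4-methoxy-2-(methoxymethoxy)phenyl]-3-(5-methoxy-2,2-dimethyl-2H-chromen-6-yl)prop-2-en-1-one | COCOc1cc(OC)ccc1C(=O)/C=C/c1ccc2OC(C)(C)C=Cc2c1OC
F2 | step 4 | [4-methoxy-2-(methoxymethoxy)phenyl][(2S*,3R*)-3-(5-methoxy-2,2-dimethyl-2H-chromen-6-yl)oxiran-2-yl]methanone (racemic trans-epoxide, one enantiomer drawn) | COCOc1cc(OC)ccc1C(=O)[C@H]1O[C@@H]1c1ccc2OC(C)(C)C=Cc2c1OC
F3 | step 4 | 3-[4-methoxy-2-(methoxymethoxy)phenyl]-2-(5-methoxy-2,2-dimethyl-2H-chromen-6-yl)-3-oxopropanal (racemic) | COCOc1cc(OC)ccc1C(=O)C(C=O)c1ccc2OC(C)(C)C=Cc2c1OC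
F4 | step 4 | 2-hydroxy-7-methoxy-3-(5-methoxy-2,2-dimethyl-2H-chromen-6-yl)chroman-4-one (racemic, diastereomer mixture) | OC1Oc2cc(OC)ccc2C(=O)C1c1ccc2OC(C)(C)C=Cc2c1OC
F5 | step 5 | 1-(2-hydroxy-4-methoxyphenyl)-3-methoxy-2-(5-methoxy-2,2-dimethyl-2H-chromen-6-yl)prop-2-en-1-one (E/Z mixture) | COC=C(C(=O)c1ccc(OC)cc1O)c1ccc2OC(C)(C)C=Cc2c1OC
F6 | step 1 | 2-hydroxy-4-[(2-methylbut-3-yn-2-yl)oxy]benzaldehyde | O=Cc1ccc(OC(C)(C)C#C)cc1O
F7 | step 1 | 2,4-dihydroxy-3-(3-methylbuta-1,2-dien-1-yl)benzaldehyde | O=Cc1ccc(O)c(C=C=C(C)C)c1O
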